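I had to decide which flask to charge for the most target, so I first asked what a flask could give.

common to all: starting material 10 mM

| charge | reagent | second substrate | protic impurity | temperature | remark | time |
|---|---|---|---|---|---|---|
| dusk | 9 mM | 5 mM | 10 mM | −35 °C | run made earlier |  |
| midnight | 9 mM | 7.5 mM | 10 mM | 0 °C | run made earlier |  |
| amber | 9.00 mM | 10.0 mM | 10.0 mM | 15 °C |  | 5.0 h |
| teal | 9.00 mM | 10.0 mM | 10.0 mM | −30 °C |  | 5.0 h |
| red | 9.00 mM | 10.0 mM | 10.0 mM | 30 °C |  | 5.0 h |
| ochre | 9.00 mM | 10.0 mM | 10.0 mM | −20 °C |  | 5.0 h |
| green | 9.00 mM | 10.0 mM | 10.0 mM | 0 °C |  | 5.0 h |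

| run | time / h | target / % |
|---|---|---|
| dusk | 2.50 | 14.7 |
| dusk | 5.00 | 22.2 |
| dusk | 8.00 | 26.8 |
| dusk | 12.0 | 25.0 |
| dusk | 15.0 | 25.3 |
| midnight | 0.417 | 33.1 |
| midnight | 0.833 | 35.3 |
| midnight | 1.33 | 36.3 |
| midnight | 1.50 | 35.7 |
| midnight | 2.00 | 36.0 |
| midnight | 2.50 | 35.7 |
| midnight | 3.00 | 35.3 |

(each reading ± 1 percentage point)

* the flasks by amount of target, in percent of the starting material charged, highest first, at 5.0 h (amber / teal / red / ochre / green)
* the same order at 15 min (amber / teal / red / ochre / green)
* the amount of target, in percent of the starting material charged of the flask you put first, at 5.0 h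
* the amount of target, in percent of the starting material charged of the flask you put last, at 5.0 h

- the numbers in the tables scatter by 1 percentage point (one standard deviation)
- candidate steps: starting material + reagent -> target; second substrate + reagent -> second product; starting material + protic impurity -> quenched substrate; target <-> isomer of the product

Each flask takes 9.00 mM of reagent against 10 mM of starting material, less, and target needs one reagent per starting material, so by these two charges reagent is the limiting reagent and my first answer was a ceiling of 90.0% of the starting material charged. The earlier runs stayed well under that ceiling: target levelled near 25.3% in dusk and 36.0% in midnight.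

So I went round again with the reagent yield, the target standing in the flask per reagent charged, read from those plateaus with their scatter: 28.1% in dusk and 40.0% in midnight. Red stands one step further along that line, with second substrate up by 2.50 mM, as it rose by 2.50 mM from dusk to midnight, and temperature going from 0 °C to 30 °C after going from −35 °C to 0 °C. I therefore added the whole rise once more and carried a reagent yield of 51.9% for red. Put back into the ceiling, this gave 46.7% of target, so I would charge red. The yield is a plateau figure, and dusk stood lower at 5.00 h, at 22.2%, than at its last reading, so I did not apply it to the cold flasks at that hour.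

The forecast gave red > amber > green > ochre > teal at 5.0 h and red > amber > green > ochre > teal at 15 min, with 41% for the first flask and 23% for the last, holding that “warming favours the productive step”. The flasks gave red > amber > green > teal > ochre at 5.0 h and red > amber > green > ochre > teal at 15 min, with red at 48.5% and ochre at 17.3%.

    starting material + reagent → target (k = 0.130 M⁻¹ s⁻¹, Ea = 58.0 kJ mol⁻¹)
    second substrate + reagent → second product (k = 0.0940 M⁻¹ s⁻¹, Ea = 45.0 kJ mol⁻¹)
    starting material + protic impurity → quenched substrate (k = 0.0700 M⁻¹ s⁻¹, Ea = 51.0 kJ mol⁻¹)
    target ⇌ isomer of the product (K = 0.270, k = 9.50 × 10⁻⁴ s⁻¹, Ea = 73.0 kJ mol⁻¹, ΔH = −49.0 kJ mol⁻¹)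
    (constants at 0 °C)

Red's reagent yield came to 53.8% against my 51.9%. I then ran the same reckoning on the neighbour, red with 40 mM of starting material: the ceiling fell to 22.5%, and my 51.9% made that 11.7% of target. The neighbour held 19.5%, a reagent yield of 86.6%, higher than red's. Its reagent stood at 0% of its charge, and its second product came to 0.957 mM against 4.00 mM in red.

The numbers in the tables were computed for substances that don't exist; scatter was added.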